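A percentage point of the X charged is the unit you reckon in here.

| flask | X | E | temperature | remark | time |
|---|---|---|---|---|---|
| autumn | 0.025 M | 0.10 M | −10 °C | run made earlier |  |
| summer | 0.038 M | 0.10 M | 1 °C | run made earlier |  |
| midnight | 0.050 M | 0.20 M | −10 °C | run made earlier |  |
| maple | 0.050 M | 0.100 M | 5 °C |  | 8.0 min |
| birch | 0.050 M | 0.100 M | −15 °C |  | 8.0 min |

| run | time / min | Z / % | X / % |
|---|---|---|---|
| autumn | 3.00 | 12 | 27 |
| autumn | 5.00 | 19 | 18 |
| autumn | 8.00 | 23 | 14 |
| autumn | 10.0 | 26 | 10 |
| summer | 0.667 | 7 | 46 |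
| summer | 1.50 | 13 | 26 |
| summer | 3.00 | 24 | 21 |
| summer | 5.00 | 24 | 14 |
| midnight | 1.33 | 8 | 29 |
| midnight | 3.00 | 14 | 17 |
| midnight | 6.00 | 23 | 11 |
| midnight | 10.0 | 26 | 3 |

(each reading ± 1.5 percentage points)

- the flask that comes out highest in amount of Z, in percent of the X charged, or "all alike" when all lie within 1.5 percentage points (maple / birch / all alike)
- Z at the end, in percent of the X charged, maple
- Z at the end, in percent of the X charged, birch

- the analysis behind the earlier runs scatters by 1.5 percentage points, standard deviation

Reckon Z at the end as the X consumed times a ratio, then ask which input must be known well. X left over is the small term, a correction: midnight reads 11% at 6.00 min and 3% at 10.0 min, and that spread of 8 percentage points reaches Z at about a quarter of its size. The scatter of a Z reading, 1.5 points, enters the ratio directly. The ratio weighs most, since it multiplies nearly all of the charge. Its weak point is that maple holds half the E of midnight at the same X.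

So take the yield on consumed X, Z divided by X consumed at each run's last reading, averaged over the runs: r = 0.279. My own reckoning takes midnight's mean X left for maple, giving 25.9%, and autumn's 14% at 8.00 min for birch, giving 24.0%.

The forecast names maple, with 29% (25% to 33%) for maple and 24% (19% to 28%) for birch: “Maple is nearly finished”. My maple figure lies lower than that.

The flasks give 15.7% for maple and 12.5% for birch, so maple comes out highest.

    2 E → J (k = 0.302 L mol⁻¹ s⁻¹, Ea = 48.0 kJ mol⁻¹)
    X + E → X.E (k = 0.427 L mol⁻¹ s⁻¹, Ea = 42.0 kJ mol⁻¹)
    X + X.E → X.X.E (k = 0.336 L mol⁻¹ s⁻¹, Ea = 42.0 kJ mol⁻¹)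
    X.E ⇌ Z (K = 0.929, k = 0.0220 s⁻¹, Ea = 73.0 kJ mol⁻¹, ΔH = −82.0 kJ mol⁻¹)
    Z ⇌ Q (K = 0.515, k = 0.205 s⁻¹, Ea = 74.0 kJ mol⁻¹, ΔH = −22.0 kJ mol⁻¹)
    (constants at 5 °C)

Maple's yield on consumed X is 0.164 at conversion 95.7%, well below r. Birch's yield is 0.149 at conversion 83.7%, also below r. Part of birch's shortfall arises because Z passes on to Q and the reading comes at 8.00 min: with the path from Z to Q taken away, birch ends at 24.4% of Z, and left until 80.0 min it stands at 22.2%, against 12.5%. On a neighbour of maple with 0.013 M of X, r and the 6.04% of X left there give 26.2%; the computed result is 27.7%.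

The numbers in the tables stem from a simulated flask from invented constants, and the scatter is random.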